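Cuts (retro): acetate O–acyl bond; C5–CH3 raised to C5–CHO; imidazole C2–N3; amide N–C(O); isoxazole C3–C4 and C5–O1.
Feature: N3–C4(arylethyl)–C5–CH3 of the imidazole is the N2–C3–C4–C5 edge of an isoxazole ring. N1–C2 with the four-carbon chain is an amide on isoxazole C4.
Forward: nitrile oxide plus nitroenamine build the isoxazole ring; NO2 becomes NH2; the amine opens δ-valerolactone and so attaches the chain.
N–O hydrogenolysis opens the isoxazole and base recloses the same atoms as the imidazole ring (5-carbaldehyde). Wolff–Kishner reduction gives the methyl group and acetylation comes last.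
The chain oxygen is carried as free OH because ring closure and deoxygenation are both strongly basic.
Stereochemistry: none in the target; only the transient alkene geometry of the opened enal matters, and it is resolved in the key step.

Key step: step 6

Assumption: the two N–H tautomers of every imidazole interconvert rapidly, so the locants 4 and 5 follow the SMILES as drawn.

Step 1
Reactants: 1 3-(3,4-dimethoxyphenyl)propan-1-ol
Product: 2 3-(3,4-dimethoxyphenyl)propanal
Conditions: TEMPO (10 mol %), PhI(OAc)2 (1.1 equiv), CH2Cl2, rt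
Reagents that add atoms: none
Why: TEMPO-catalysed oxoammonium oxidation of a primary alcohol should stop at the aldehyde under nearly neutral conditions that leave the electron-rich dimethoxyarene untouched.

Step 2
Reactants: 2 3-(3,4-dimethoxyphenyl)propanal
Product: 3 3-(3,4-dimethoxyphenyl)propanal oxime
Conditions: NH2OH·HCl, NaOAc, EtOH–H2O, rt
Reagents that add atoms: hydroxylamine hydrochloride, NO.Cl
Why: Oxime condensation of an unhindered aliphatic aldehyde with buffered hydroxylamine is fast, and the oxime geometry is irrelevant because both isomers lead to the same nitrile oxide.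

Step 3
Reactants: 3 3-(3,4-dimethoxyphenyl)propanal oxime; 4 (E)-N,N-dimethyl-2-nitroethenamine
Product: 8 3-[2-(3,4-dimethoxyphenyl)ethyl]-4-nitroisoxazole, via hydroximoyl chloride 5 (not isolated), via nitrile oxide 6 (not isolated), via trans-aminoisoxazoline 7 (not isolated)
Conditions: NCS (1.0 equiv), DMF, 0 °C → rt; then 4, Et3N (slow addition), 0 °C → rt; 1 M HCl work-up
Reagents that add atoms: none
Why: In this Huisgen 1,3-dipolar cycloaddition the nucleophilic nitro-bearing carbon of the push–pull alkene bonds to the nitrile oxide carbon and the oxygen bonds to the amino-bearing carbon, and loss of dimethylamine from 7 erases both transient stereocentres and aromatises to the 4-nitroisoxazole with C5–H.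

Step 4
Reactants: 8 3-[2-(3,4-dimethoxyphenyl)ethyl]-4-nitroisoxazole
Product: 9 3-[2-(3,4-dimethoxyphenyl)ethyl]isoxazol-4-amine
Conditions: SnCl2·2H2O, conc. HCl, EtOH, 0 °C → rt; cold aq. NaHCO3 work-up
Reagents that add atoms: none
Why: Nitro-to-amine reduction with divalent tin in acid is the classical entry to 4-aminoisoxazoles, because the nitro group accepts electrons far faster than the ring N–O bond that catalytic hydrogenation would endanger.

Step 5
Reactants: 9 3-[2-(3,4-dimethoxyphenyl)ethyl]isoxazol-4-amine; 10 δ-valerolactone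
Product: 12 N-{3-[2-(3,4-dimethoxyphenyl)ethyl]isoxazol-4-yl}-5-hydroxypentanamide, via dimethylaluminium amide 11 (not isolated)
Conditions: AlMe3 (toluene solution), CH2Cl2, 0 °C → rt; then 10 (1.05 equiv), 40 °C; aq. Rochelle salt work-up
Reagents that add atoms: none
Why: In this Weinreb-type aluminium amide aminolysis the weakly nucleophilic heteroarylamine is activated as 11, which opens the lactone at its acyl carbon and gives amide and free primary alcohol in one operation, and any oligoester from further lactone opening would be saponified to the same chain in step 6.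

Step 6
Reactants: 12 N-{3-[2-(3,4-dimethoxyphenyl)ethyl]isoxazol-4-yl}-5-hydroxypentanamide
Product: 15 4-[2-(3,4-dimethoxyphenyl)ethyl]-2-(4-hydroxybutyl)-1H-imidazole-5-carbaldehyde, via E-enaminal 13 (not isolated), via Z-enaminal 14 (not isolated)
Conditions: H2 (1 atm), 10% Pd/C, EtOH, rt; filter; NaOH (1.5 equiv), EtOH, 45 °C; AcOH to pH 7
Reagents that add atoms: none
Why: Palladium-catalysed hydrogenolysis cleaves the weak O1–N2 bond and tautomerisation gives the push–pull enaminal 13; the closest known reaction type is the reductive opening of 4-acylaminoisoxazoles followed by base-induced recyclisation to 4(5)-acylimidazoles. Because N2 and C5 were both ring neighbours of the C3–C4 bond, 13 is formed with NH2 syn to the formyl group (hydrogen-bonded) and anti to the amide nitrogen, so it cannot close as formed. Hydroxide deprotonates it to a delocalised N–C–C–C–O anion with low C3–C4 bond order, rotation gives 14, and only this isomer places the nucleophilic nitrogen beside the amide carbonyl. Attack on that carbonyl is a 5-exo-trig closure that forms the C2–N3 bond, and loss of water from the tetrahedral adduct gives the aromatic imidazole irreversibly, which drains the E/Z equilibrium. No stereocentre is created. The step needs N–O cleavage without reduction of the vinylogous formamide, secured by 1 atm H2 at rt and the low electrophilicity of the conjugated aldehyde, and it needs the nitrogen to stay on the former C3, secured by adding no external ammonia and by a substrate whose other groups, the free hydroxyl included, are inert to NaOH.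

Step 7
Reactants: 15 4-[2-(3,4-dimethoxyphenyl)ethyl]-2-(4-hydroxybutyl)-1H-imidazole-5-carbaldehyde
Product: 17 cypholophine (4-{4-[2-(3,4-dimethoxyphenyl)ethyl]-5-methyl-1H-imidazol-2-yl}butan-1-ol), via hydrazone 16 (not isolated)
Conditions: N2H4·H2O, KOH, diethylene glycol, 130 °C → 195 °C
Reagents that add atoms: none
Why: In this Wolff–Kishner reduction (Huang-Minlon variant) hydrazone 16 forms at the lower temperature and loses N2 under hot KOH, turning the heteroaryl aldehyde into the methyl group in one operation, while the alcohol, the imidazole and the non-conjugated aryl methyl ethers tolerate the base.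

Step 8
Reactants: 17 cypholophine
Product: 18 O-acetylcypholophine (4-{4-[2-(3,4-dimethoxyphenyl)ethyl]-5-methyl-1H-imidazol-2-yl}butyl acetate)
Conditions: Ac2O (1.5 equiv), pyridine, CH2Cl2, rt; MeOH quench
Reagents that add atoms: acetic anhydride, CC(=O)OC(C)=O
Why: This is a standard O-acetylation of a primary alcohol, and any acetyl group taken up by the ring nitrogen is itself an acyl donor that is solvolysed in the methanol quench, so only the ester should remain.

Compound list
1 | 3-(3,4-dimethoxyphenyl)propan-1-ol | COc1ccc(CCCO)cc1OC | starting material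
2 | 3-(3,4-dimethoxyphenyl)propanal | COc1ccc(CCC=O)cc1OC | intermediate
3 | 3-(3,4-dimethoxyphenyl)propanal oxime (E/Z mixture, geometry of no consequence) | COc1ccc(CCC=NO)cc1OC | intermediate
4 | (E)-N,N-dimethyl-2-nitroethenamine | CN(C)/C=C/[N+](=O)[O-] | starting material
5 | 3-(3,4-dimethoxyphenyl)-N-hydroxypropanimidoyl chloride | COc1ccc(CCC(Cl)=NO)cc1OC | intermediate
6 | 3-(3,4-dimethoxyphenyl)propanenitrile oxide | COc1ccc(CCC#[N+][O-])cc1OC | intermediate
7 | trans-3-[2-(3,4-dimethoxyphenyl)ethyl]-N,N-dimethyl-4-nitro-4,5-dihydroisoxazol-5-amine (racemic, one enantiomer drawn) | CN(C)[C@@H]1ON=C(CCc2ccc(OC)c(OC)c2)[C@H]1[N+](=O)[O-] | intermediate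
8 | 3-[2-(3,4-dimethoxyphenyl)ethyl]-4-nitroisoxazole | COc1ccc(CCc2nocc2[N+](=O)[O-])cc1OC | intermediate
9 | 3-[2-(3,4-dimethoxyphenyl)ethyl]isoxazol-4-amine | COc1ccc(CCc2nocc2N)cc1OC | intermediate
10 | δ-valerolactone (tetrahydro-2H-pyran-2-one) | O=C1CCCCO1 | starting material
11 | dimethylaluminium amide of 9 | C[Al](C)Nc1conc1CCc1ccc(OC)c(OC)c1 | intermediate
12 | N-{3-[2-(3,4-dimethoxyphenyl)ethyl]isoxazol-4-yl}-5-hydroxypentanamide | COc1ccc(CCc2nocc2NC(=O)CCCCO)cc1OC | intermediate
13 | N-[(2E)-3-amino-5-(3,4-dimethoxyphenyl)-1-oxopent-2-en-2-yl]-5-hydroxypentanamide (NH2 syn to CHO) | N/C(CCc1ccc(OC)c(OC)c1)=C(C=O)/NC(=O)CCCCO | intermediate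
14 | N-[(2Z)-3-amino-5-(3,4-dimethoxyphenyl)-1-oxopent-2-en-2-yl]-5-hydroxypentanamide (NH2 syn to the amide nitrogen) | N/C(CCc1ccc(OC)c(OC)c1)=C(C=O)\NC(=O)CCCCO | intermediate
15 | 4-[2-(3,4-dimethoxyphenyl)ethyl]-2-(4-hydroxybutyl)-1H-imidazole-5-carbaldehyde | COc1ccc(CCc2nc(CCCCO)[nH]c2C=O)cc1OC | intermediate
16 | hydrazone of 15 | COc1ccc(CCc2nc(CCCCO)[nH]c2/C=N/N)cc1OC | intermediate
17 | cypholophine, 4-{4-[2-(3,4-dimethoxyphenyl)ethyl]-5-methyl-1H-imidazol-2-yl}butan-1-ol | COc1ccc(CCc2nc(CCCCO)[nH]c2C)cc1OC | intermediate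
18 | O-acetylcypholophine, 4-{4-[2-(3,4-dimethoxyphenyl)ethyl]-5-methyl-1H-imidazol-2-yl}butyl acetate | COc1ccc(CCc2nc(CCCCOC(C)=O)[nH]c2C)cc1OC | target

Total steps: 8. Longest linear sequence: 8 steps (1 → 18); 4 and 10 enter as purchased reagents.

Steps most likely to fail

Step 6.
- **Risk:** Ring closure has to wait for the E → Z turn of the opened enal. Meanwhile hydroxide may attack the vinylogous formamide, so that ammonia or the formyl carbon is lost, or the nitrogen migrates to the formyl carbon, before the ring forms.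
- **Fallback:** It sets out from 12 and comes back at 15. The amide is made more electrophilic under water-free conditions, in place of making the amine more nucleophilic with base.
 - The hydrogenolysis is run in EtOAc and 13 is isolated.
 - 13 is then heated in hexamethyldisilazane and toluene with catalytic (NH4)2SO4. This is the silylative cyclodehydration used to close 5-acylamino-6-aminouracils to xanthines.
 - O-Silylation should turn the amide into a silyl imidate, thermal equilibration through the imine tautomer should supply 14, and the oxygen should leave as siloxane.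
 - The hydroxyl is silylated on the way, giving 4-[2-(3,4-dimethoxyphenyl)ethyl]-2-[4-(trimethylsilyloxy)butyl]-1H-imidazole-5-carbaldehyde F1.
 - Stirring with methanol removes this silyl group, and any silyl group on the ring nitrogen, to give 15.

Step 3.
- **Risk:** The aliphatic nitrile oxide may dimerise faster than it adds to the deactivated push–pull alkene. Liberated dimethylamine may add to the dipole or to the electrophilic C5 of the product, and NCS may chlorinate the electron-rich arene.
- **Fallback:** It sets out from 3 and comes back at 9, so step 4 is bypassed as well.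
 - Nitrile oxide 6 is generated as before but trapped with ethyl (E)-3-(dimethylamino)acrylate, an enamine dipolarophile without the strongly deactivating nitro group.
 - The adduct, ethyl trans-5-(dimethylamino)-3-[2-(3,4-dimethoxyphenyl)ethyl]-4,5-dihydroisoxazole-4-carboxylate F2, loses dimethylamine to give ethyl 3-[2-(3,4-dimethoxyphenyl)ethyl]isoxazole-4-carboxylate F3.
 - Acid hydrolysis (6 M HCl, AcOH, 90 °C) gives 3-[2-(3,4-dimethoxyphenyl)ethyl]isoxazole-4-carboxylic acid F4. Base is avoided because hydroxide attacks C5-unsubstituted isoxazole esters.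
 - Curtius rearrangement with DPPA and Et3N in t-BuOH at 85 °C passes through 3-[2-(3,4-dimethoxyphenyl)ethyl]isoxazole-4-carbonyl azide F5 and 3-[2-(3,4-dimethoxyphenyl)ethyl]-4-isocyanatoisoxazole F6.
 - The isocyanate is trapped as tert-butyl {3-[2-(3,4-dimethoxyphenyl)ethyl]isoxazol-4-yl}carbamate F7.
 - HCl in dioxane followed by aqueous NaHCO3 releases 9.

Step 7.
- **Risk:** Nitrogen loss from the hydrazone of an anionic imidazolide may be sluggish. Azine formation and partial O-demethylation at 195 °C may compete.
- **Fallback:** It sets out from 15 and comes back at 18, replacing steps 7 and 8 with a mild stepwise deoxygenation.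
 - Ac2O in pyridine with a methanol quench gives 4-{4-[2-(3,4-dimethoxyphenyl)ethyl]-5-formyl-1H-imidazol-2-yl}butyl acetate F8.
 - NaBH4 in EtOH at 0 °C should reduce only the aldehyde, giving 4-{4-[2-(3,4-dimethoxyphenyl)ethyl]-5-(hydroxymethyl)-1H-imidazol-2-yl}butyl acetate F9.
 - SOCl2 in CH2Cl2 gives 4-{5-(chloromethyl)-4-[2-(3,4-dimethoxyphenyl)ethyl]-1H-imidazol-2-yl}butyl acetate hydrochloride F10.
 - Hydrogenolysis of the activated C–Cl bond (H2, Pd/C, EtOH) and an aqueous NaHCO3 work-up give 18.

Further compounds
F1 | step 6 | 4-[2-(3,4-dimethoxyphenyl)ethyl]-2-[4-(trimethylsilyloxy)butyl]-1H-imidazole-5-carbaldehyde | COc1ccc(CCc2nc(CCCCO[Si](C)(C)C)[nH]c2C=O)cc1OC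
F2 | step 3 | ethyl trans-5-(dimethylamino)-3-[2-(3,4-dimethoxyphenyl)ethyl]-4,5-dihydroisoxazole-4-carboxylate (racemic, one enantiomer drawn) | CN(C)[C@@H]1ON=C(CCc2ccc(OC)c(OC)c2)[C@H]1C(=O)OCC
F3 | step 3 | ethyl 3-[2-(3,4-dimethoxyphenyl)ethyl]isoxazole-4-carboxylate | CCOC(=O)c1conc1CCc1ccc(OC)c(OC)c1
F4 | step 3 | 3-[2-(3,4-dimethoxyphenyl)ethyl]isoxazole-4-carboxylic acid | OC(=O)c1conc1CCc1ccc(OC)c(OC)c1
F5 | step 3 | 3-[2-(3,4-dimethoxyphenyl)ethyl]isoxazole-4-carbonyl azide | [N-]=[N+]=NC(=O)c1conc1CCc1ccc(OC)c(OC)c1
F6 | step 3 | 3-[2-(3,4-dimethoxyphenyl)ethyl]-4-isocyanatoisoxazole | O=C=Nc1conc1CCc1ccc(OC)c(OC)c1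
F7 | step 3 | tert-butyl {3-[2-(3,4-dimethoxyphenyl)ethyl]isoxazol-4-yl}carbamate | CC(C)(C)OC(=O)Nc1conc1CCc1ccc(OC)c(OC)c1
F8 | step 7 | 4-{4-[2-(3,4-dimethoxyphenyl)ethyl]-5-formyl-1H-imidazol-2-yl}butyl acetate | COc1ccc(CCc2nc(CCCCOC(C)=O)[nH]c2C=O)cc1OC
F9 | step 7 | 4-{4-[2-(3,4-dimethoxyphenyl)ethyl]-5-(hydroxymethyl)-1H-imidazol-2-yl}butyl acetate | COc1ccc(CCc2nc(CCCCOC(C)=O)[nH]c2CO)cc1OC
F10 | step 7 | 4-{5-(chloromethyl)-4-[2-(3,4-dimethoxyphenyl)ethyl]-1H-imidazol-2-yl}butyl acetate hydrochloride | COc1ccc(CCc2nc(CCCCOC(C)=O)[nH]c2CCl)cc1OC.Cl
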